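Both 2-pyranone rings are cut at O1–C2 and C3=C4, because in each coumarin O1 is a phenol oxygen on C8a and C4 sits on the neighbouring ring carbon C4a: the pyranones map onto two salicylaldehyde units. The precursor is therefore the fully assembled bis(2-hydroxy-4-methoxy-3-alkylbenzaldehyde) ether with its single carbinol masked as a silyl ether. One treatment with Ph3P=C=C=O acylates both phenols and closes both lactones by intramolecular Wittig olefination. The chiral ether core is built beforehand from one (S)-epoxide, which serves both as electrophile and, after isomerisation, as the allylic alcohol; the formyl groups are introduced last, so no aldehyde has to be protected.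

Key step: step 10

Remark: both stereocentres of the target are (S) by CIP analysis of its SMILES; the L-fructose-derived (enantiomeric) Shi ketone is assumed to be at hand (it is prepared from L-sorbose).

Step 1
Reactants: 1 1,3-dimethoxybenzene; 2 1-bromo-3-methylbut-2-ene (prenyl bromide)
Product: 4 1,3-dimethoxy-2-(3-methylbut-2-en-1-yl)benzene, via 2,6-dimethoxyphenyllithium 3 (not isolated)
Conditions: n-BuLi, THF, 0 °C → rt; then 2, −78 °C → rt
Reagents that add atoms: none
Why: Directed ortho-metalation, in which both methoxy groups steer lithiation to C2, followed by SN2 alkylation of the aryllithium with the primary allylic bromide, places the prenyl group between the two oxygens.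

Step 2
Reactants: 4 1,3-dimethoxy-2-(3-methylbut-2-en-1-yl)benzene
Product: 5 3-methoxy-2-(3-methylbut-2-en-1-yl)phenol
Conditions: NaSEt, DMF, 130 °C; aq. HCl
Reagents that add atoms: none
Why: SN2 O-demethylation of an aryl methyl ether by thiolate should stop after one methyl group because the phenoxide formed deactivates the ring, and the two methoxy groups are equivalent, so only one monophenol can arise.

Step 3
Reactants: 5 3-methoxy-2-(3-methylbut-2-en-1-yl)phenol
Product: 6 3-methoxy-2-(3-methylbut-2-en-1-yl)phenyl pivalate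
Conditions: PivCl, Et3N, DMAP (cat.), CH2Cl2, 0 °C → rt
Reagents that add atoms: pivaloyl chloride, CC(C)(C)C(=O)Cl
Why: DMAP-catalysed O-acylation gives an aryl ester whose oxygen cannot cyclise onto the later epoxide, which tempers the nucleophilicity of the arene and which should withstand the oxidant, the aluminium amide and the Lewis acid of the following steps.

Step 4
Reactants: 6 3-methoxy-2-(3-methylbut-2-en-1-yl)phenyl pivalate
Product: 7 2-{[(2S)-3,3-dimethyloxiran-2-yl]methyl}-3-methoxyphenyl pivalate
Conditions: L-fructose-derived Shi ketone (0.3 equiv), Oxone, K2CO3, Bu4NHSO4, MeCN–CH2(OMe)2 / aq. Na2B4O7–Na2EDTA buffer (pH 10.5), 0 °C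
Reagents that add atoms: potassium peroxymonosulfate (the oxidant of Oxone), [K+].[O-]S(=O)(=O)OO
Why: Shi asymmetric epoxidation, in which the chiral dioxirane transfers oxygen to the trisubstituted alkene through a spiro transition state; the L-fructose-derived ketone should give the (S)-epoxide, since the D-fructose ketone is known to give (R)-epoxides from 2-methylalk-2-enes.

Step 5
Reactants: 7 2-{[(2S)-3,3-dimethyloxiran-2-yl]methyl}-3-methoxyphenyl pivalate (part of the material)
Product: 8 2-[(2S)-2-hydroxy-3-methylbut-3-en-1-yl]-3-methoxyphenyl pivalate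
Conditions: Et2Al(TMP) (from LiTMP + Et2AlCl), toluene, 0 °C; aq. potassium sodium tartrate
Reagents that add atoms: none
Why: Aluminium amide-mediated isomerisation of an epoxide to an allylic alcohol, in which aluminium binds the epoxide oxygen and the hindered amide removes a methyl proton in a cyclic syn-elimination; only the tertiary C–O bond breaks, so the carbinol carbon keeps its (S) configuration.

Step 6
Reactants: 7 2-{[(2S)-3,3-dimethyloxiran-2-yl]methyl}-3-methoxyphenyl pivalate; 8 2-[(2S)-2-hydroxy-3-methylbut-3-en-1-yl]-3-methoxyphenyl pivalate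
Product: 9 2-[(2S)-2-hydroxy-3-methyl-3-({(2S)-1-[2-methoxy-6-(pivaloyloxy)phenyl]-3-methylbut-3-en-2-yl}oxy)butyl]-3-methoxyphenyl pivalate
Conditions: BF3·OEt2 (0.1 equiv), 8 (3 equiv, excess recovered), 4 Å MS, CH2Cl2, −78 → −30 °C, slow addition of 7
Reagents that add atoms: none
Why: Lewis acid-catalysed alcoholysis of a trisubstituted epoxide, in which the secondary alcohol attacks the activated epoxide at its tertiary carbon (Markovnikov, borderline SN1); that carbon is not stereogenic, so both (S) centres of 7 and 8 pass into the ether unchanged.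

Step 7
Reactants: 9 hydroxy ether bis-pivalate
Product: 10 2-[(2S)-2-(tert-butyldimethylsilyloxy)-3-methyl-3-({(2S)-1-[2-methoxy-6-(pivaloyloxy)phenyl]-3-methylbut-3-en-2-yl}oxy)butyl]-3-methoxyphenyl pivalate
Conditions: TBSOTf, 2,6-lutidine, CH2Cl2, −78 → 0 °C
Reagents that add atoms: tert-butyldimethylsilyl triflate, CC(C)(C)[Si](C)(C)OS(=O)(=O)C(F)(F)F
Why: Silylation of the only free hydroxyl, a hindered secondary alcohol, with a silyl triflate and a non-nucleophilic base, masks the carbinol that would otherwise add to the ketene ylide in step 10.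

Step 8
Reactants: 10 silyl ether bis-pivalate
Product: 11 2-[(2S)-2-(tert-butyldimethylsilyloxy)-3-{[(2S)-1-(2-hydroxy-6-methoxyphenyl)-3-methylbut-3-en-2-yl]oxy}-3-methylbutyl]-3-methoxyphenol
Conditions: NaOMe, MeOH–THF, rt → 40 °C; aq. NH4Cl
Reagents that add atoms: none
Why: Methoxide transesterification of the two aryl pivalates (phenoxide as leaving group) should free both phenols, while the alkyl silyl ether, the dialkyl ether and the alkene are inert to base.

Step 9
Reactants: 11 bis-phenol silyl ether
Product: 13 3-[(2S)-2-(tert-butyldimethylsilyloxy)-3-{[(2S)-1-(3-formyl-2-hydroxy-6-methoxyphenyl)-3-methylbut-3-en-2-yl]oxy}-3-methylbutyl]-2-hydroxy-4-methoxybenzaldehyde, via bis(hydroxymethyl) bisphenol 12 (not isolated)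
Conditions: MgCl2, Et3N, (CH2O)n, THF, reflux; cold 1 M HCl
Reagents that add atoms: paraformaldehyde (as formaldehyde), C=O
Why: Magnesium-mediated ortho-formylation of phenols (Casnati–Skattebøl), in which the magnesium phenoxide delivers formaldehyde to the only free ortho position (para to OMe) and the benzylic alkoxide is then oxidised by Oppenauer-type hydride transfer to a second formaldehyde.

Step 10
Reactants: 13 bis-salicylaldehyde silyl ether; 14 (triphenylphosphoranylidene)ketene (Bestmann ylide)
Product: 16 8-[(2S)-2-(tert-butyldimethylsilyloxy)-3-{[(2S)-1-(7-methoxy-2-oxo-2H-chromen-8-yl)-3-methylbut-3-en-2-yl]oxy}-3-methylbutyl]-7-methoxy-2H-chromen-2-one, via bis(phosphoranylideneacetate) ester ylide 15 (not isolated)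
Conditions: 14 (2.4 equiv), toluene, 110 °C
Reagents that add atoms: none
Why: Each phenol O–H adds across the C=C bond of the cumulated ylide to give an aryl (triphenylphosphoranylidene)acetate (15), which forms O1–C2; the stabilised ylide carbon then attacks the ortho formyl group and the oxaphosphetane collapses to Ph3P=O and the C3=C4 bond. The closest known reaction type is the coumarin synthesis from salicylaldehydes and this ylide, an addition–intramolecular Wittig domino. Each pyranone ring closes by 6-exo-trig attack of the ylide carbon on the aldehyde, so the ring alkene can only be cis. No stereocentre is formed, and the two (S) centres lie away from the reacting sites and are not touched under neutral conditions. The step needs chemoselectivity for phenol over alcohol, which the silyl ether on the only carbinol secures, and intramolecular over intermolecular olefination, which the ortho placement of OH and CHO on each ring secures. The acid-sensitive tertiary and allylic ether should survive because neither acid nor base is added.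

Step 11
Reactants: 16 bis-coumarin silyl ether
Product: 17 8-[(2S)-2-hydroxy-3-{[(2S)-1-(7-methoxy-2-oxo-2H-chromen-8-yl)-3-methylbut-3-en-2-yl]oxy}-3-methylbutyl]-7-methoxy-2H-chromen-2-one (target)
Conditions: HF·pyridine, pyridine, THF, 0 °C → rt
Reagents that add atoms: none
Why: Fluoride-mediated cleavage of the silyl ether, buffered with pyridine, should leave the lactones, the tertiary and allylic ether and both stereocentres untouched.

Compound list
1 | 1,3-dimethoxybenzene | COc1cccc(OC)c1 | starting material
2 | 1-bromo-3-methylbut-2-ene (prenyl bromide) | CC(C)=CCBr | starting material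
3 | 2,6-dimethoxyphenyllithium (formed in the flask) | [Li]c1c(OC)cccc1OC | intermediate
4 | 1,3-dimethoxy-2-(3-methylbut-2-en-1-yl)benzene | COc1cccc(OC)c1CC=C(C)C | intermediate
5 | 3-methoxy-2-(3-methylbut-2-en-1-yl)phenol | COc1cccc(O)c1CC=C(C)C | intermediate
6 | 3-methoxy-2-(3-methylbut-2-en-1-yl)phenyl pivalate | COc1cccc(OC(=O)C(C)(C)C)c1CC=C(C)C | intermediate
7 | 2-{[(2S)-3,3-dimethyloxiran-2-yl]methyl}-3-methoxyphenyl pivalate | CC1(C)O[C@H]1Cc1c(OC)cccc1OC(=O)C(C)(C)C | intermediate
8 | 2-[(2S)-2-hydroxy-3-methylbut-3-en-1-yl]-3-methoxyphenyl pivalate | C=C(C)[C@@H](O)Cc1c(OC)cccc1OC(=O)C(C)(C)C | intermediate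
9 | 2-[(2S)-2-hydroxy-3-methyl-3-({(2S)-1-[2-methoxy-6-(pivaloyloxy)phenyl]-3-methylbut-3-en-2-yl}oxy)butyl]-3-methoxyphenyl pivalate | C=C(C)[C@H](Cc1c(OC)cccc1OC(=O)C(C)(C)C)OC(C)(C)[C@@H](O)Cc1c(OC)cccc1OC(=O)C(C)(C)C | intermediate
10 | tert-butyldimethylsilyl ether of 9 at the (S)-carbinol | C=C(C)[C@H](Cc1c(OC)cccc1OC(=O)C(C)(C)C)OC(C)(C)[C@@H](O[Si](C)(C)C(C)(C)C)Cc1c(OC)cccc1OC(=O)C(C)(C)C | intermediate
11 | 2-[(2S)-2-(tert-butyldimethylsilyloxy)-3-{[(2S)-1-(2-hydroxy-6-methoxyphenyl)-3-methylbut-3-en-2-yl]oxy}-3-methylbutyl]-3-methoxyphenol | C=C(C)[C@H](Cc1c(OC)cccc1O)OC(C)(C)[C@@H](O[Si](C)(C)C(C)(C)C)Cc1c(OC)cccc1O | intermediate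
12 | bis(salicyl alcohol): 11 carrying CH2OH ortho to each phenol OH and para to each OMe, (S,S) (formed in the flask) | C=C(C)[C@H](Cc1c(OC)ccc(CO)c1O)OC(C)(C)[C@@H](O[Si](C)(C)C(C)(C)C)Cc1c(OC)ccc(CO)c1O | intermediate
13 | 3-[(2S)-2-(tert-butyldimethylsilyloxy)-3-{[(2S)-1-(3-formyl-2-hydroxy-6-methoxyphenyl)-3-methylbut-3-en-2-yl]oxy}-3-methylbutyl]-2-hydroxy-4-methoxybenzaldehyde | C=C(C)[C@H](Cc1c(OC)ccc(C=O)c1O)OC(C)(C)[C@@H](O[Si](C)(C)C(C)(C)C)Cc1c(OC)ccc(C=O)c1O | intermediate
14 | (triphenylphosphoranylidene)ketene | O=C=C=P(c1ccccc1)(c1ccccc1)c1ccccc1 | starting material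
15 | bis[aryl (triphenylphosphoranylidene)acetate] of 13, both phenols acylated, (S,S) (formed in the flask) | C=C(C)[C@H](Cc1c(OC)ccc(C=O)c1OC(=O)C=P(c1ccccc1)(c1ccccc1)c1ccccc1)OC(C)(C)[C@@H](O[Si](C)(C)C(C)(C)C)Cc1c(OC)ccc(C=O)c1OC(=O)C=P(c1ccccc1)(c1ccccc1)c1ccccc1 | intermediate
16 | 8-[(2S)-2-(tert-butyldimethylsilyloxy)-3-{[(2S)-1-(7-methoxy-2-oxo-2H-chromen-8-yl)-3-methylbut-3-en-2-yl]oxy}-3-methylbutyl]-7-methoxy-2H-chromen-2-one | C=C(C)[C@H](Cc1c(OC)ccc2ccc(=O)oc12)OC(C)(C)[C@@H](O[Si](C)(C)C(C)(C)C)Cc1c(OC)ccc2ccc(=O)oc12 | intermediate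
17 | 8-[(2S)-2-hydroxy-3-{[(2S)-1-(7-methoxy-2-oxo-2H-chromen-8-yl)-3-methylbut-3-en-2-yl]oxy}-3-methylbutyl]-7-methoxy-2H-chromen-2-one | C=C(C)[C@H](Cc1c(OC)ccc2ccc(=O)oc12)OC(C)(C)[C@@H](O)Cc1c(OC)ccc2ccc(=O)oc12 | target

Total step count: 11. Longest linear sequence: 11 steps (steps 1–11 in one line; epoxide 7 enters step 6 directly and, after step 5, as alcohol 8).

Steps most likely to fail

1. Step 6 (ether union). The activated epoxide may be drained by 1,2-hydride shift to the ketone, by proton loss or by self-addition before the hindered secondary alcohol attacks, and the ortho-methoxy oxygen may intercept the developing tertiary cation. Fallback, setting out from 7: acid-catalysed hydrolysis (HClO4 cat., THF–H2O; water enters at the tertiary carbon, the stereocentre is retained) should give the diol 2-[(2S)-2,3-dihydroxy-3-methylbutyl]-3-methoxyphenyl pivalate F1. Selective silylation of its secondary hydroxyl (TBSCl, imidazole, DMF) should give the tertiary alcohol 2-[(2S)-2-(tert-butyldimethylsilyloxy)-3-hydroxy-3-methylbutyl]-3-methoxyphenyl pivalate F2. Cl3CCN with catalytic DBU in CH2Cl2 should convert it into the tertiary trichloroacetimidate 2-[(2S)-2-(tert-butyldimethylsilyloxy)-3-methyl-3-(2,2,2-trichloroacetimidoyloxy)butyl]-3-methoxyphenyl pivalate F3. Acid-catalysed tert-alkyl transfer from F3 to alcohol 8 (TMSOTf cat., cyclohexane–CH2Cl2, −20 °C) should then give the silylated ether directly, so the fallback rejoins the route at 10 and step 7 is no longer needed.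

2. Step 5 (epoxide to allylic alcohol). The amide may abstract a benzylic proton instead of a methyl proton, which would open the epoxide the wrong way, or the aluminium reagent may attack the aryl ester. Fallback, setting out from 7: single-electron opening with the trivalent titanium reagent Cp2TiCl (from Cp2TiCl2 and Mn dust, THF, rt). Homolysis of the tertiary C–O bond gives the tertiary β-titanoxy radical, and loss of a methyl hydrogen atom to a second equivalent of Cp2TiCl should give the isopropenyl carbinol. This radical route tolerates esters, makes no new compound (F0) and rejoins the route at 8.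

3. Step 9 (twofold ortho-formylation). One ring may stop at the hydroxymethyl stage, or further reaction with formaldehyde may give methoxymethylated material, which would leave mixtures at a late stage. Fallback, setting out from 11: phenylboronic acid-templated ortho-hydroxymethylation (PhB(OH)2, (CH2O)n, EtCO2H cat., toluene, reflux with removal of water) should give the bis(2-phenyl-4H-1,3,2-benzodioxaborin) of 11 F4. Transesterification with propane-1,3-diol should release the bis(salicyl alcohol) 12, here isolated, and oxidation of its two benzylic alcohols with MnO2 in CH2Cl2 rejoins the route at 13.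

Further compounds
F1 | step 6 | 2-[(2S)-2,3-dihydroxy-3-methylbutyl]-3-methoxyphenyl pivalate | CC(C)(O)[C@@H](O)Cc1c(OC)cccc1OC(=O)C(C)(C)C
F2 | step 6 | 2-[(2S)-2-(tert-butyldimethylsilyloxy)-3-hydroxy-3-methylbutyl]-3-methoxyphenyl pivalate | CC(C)(O)[C@@H](O[Si](C)(C)C(C)(C)C)Cc1c(OC)cccc1OC(=O)C(C)(C)C
F3 | step 6 | 2-[(2S)-2-(tert-butyldimethylsilyloxy)-3-methyl-3-(2,2,2-trichloroacetimidoyloxy)butyl]-3-methoxyphenyl pivalate | CC(C)(OC(=N)C(Cl)(Cl)Cl)[C@@H](O[Si](C)(C)C(C)(C)C)Cc1c(OC)cccc1OC(=O)C(C)(C)C
F0 | step 5 | none | none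
F4 | step 9 | bis(2-phenyl-4H-1,3,2-benzodioxaborin) of 11, each phenol O and its new ortho CH2O bridged by B–Ph, (S,S) | C=C(C)[C@H](Cc1c(OC)ccc2c1OB(c1ccccc1)OC2)OC(C)(C)[C@@H](O[Si](C)(C)C(C)(C)C)Cc1c(OC)ccc2c1OB(c1ccccc1)OC2
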